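**Retrosynthetic overview**
1. Target ⇒ its tri-O-allyl ether (global deallylation last) ⇒ the corresponding chalcone (chemoselective 1,4-reduction).
2. Chalcone ⇒ Claisen–Schmidt aldol condensation of 2',4'-bis(allyloxy)acetophenone with an 8-allyloxy-2H-chromene-5-carbaldehyde; this is the key C–C bond joining the two fragments.
3. Chromene aldehyde ⇒ 5-bromo-8-fluoro-2H-chromene: Br→CHO by lithiation/DMF, then the fluorine para to CHO is exchanged for allyloxy by SNAr.
4. The pyran ring is the only ring made (both benzene rings are bought); it is closed by ring-closing metathesis of a 2-vinylaryl tertiary allyl ether, after the side-chain E-allylic tertiary alcohol has been made from the prenyl terminus (epoxide → selenide → selenoxide elimination).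
5. Quaternary (R) centre ⇒ chiral pool: (R)-linalool is O-arylated by SNAr on 6-bromo-2,3-difluorobenzaldehyde, and its C–O bond is never broken afterwards.

Assumption: commercial (R)-(−)-linalool is taken at ≥97% ee; no bond to its stereocentre is broken, so this ee is carried into the target.

**Route**

Step 1
Reactants: 1 (R)-(−)-linalool [(3R)-3,7-dimethylocta-1,6-dien-3-ol] (1.15 equiv); 2 6-bromo-2,3-difluorobenzaldehyde
Product: 4 6-bromo-2-{[(3R)-3,7-dimethylocta-1,6-dien-3-yl]oxy}-3-fluorobenzaldehyde, via potassium (R)-linaloolate 3 (not isolated)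
Conditions: KN(SiMe3)2 (1.1 equiv), THF, 0 °C, 20 min; then 2, −78 → 0 °C
Reagents that add atoms: none
Why: Nucleophilic aromatic substitution (addition–elimination) displaces the fluorine ortho to the formyl group (further activated by the neighbouring fluorine) with the tertiary alkoxide, and because the C–O bond of linalool is never broken its (R) configuration becomes that of the future C2 with retention.

Step 2
Reactants: 4 6-bromo-2-{[(3R)-3,7-dimethylocta-1,6-dien-3-yl]oxy}-3-fluorobenzaldehyde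
Product: 5 1-bromo-3-{[(3R)-3,7-dimethylocta-1,6-dien-3-yl]oxy}-2-ethenyl-4-fluorobenzene
Conditions: Ph3PCH3Br (1.5 equiv), KOtBu (1.4 equiv), THF, 0 °C → rt
Reagents that add atoms: methyltriphenylphosphonium bromide, C[P+](c1ccccc1)(c1ccccc1)c1ccccc1.[Br-]
Why: Wittig methylenation with the non-stabilised ylide converts the hindered, non-enolisable aldehyde into the styrene needed for ring closure without touching the base-stable tertiary allyl aryl ether.

Step 3
Reactants: 5 1-bromo-3-{[(3R)-3,7-dimethylocta-1,6-dien-3-yl]oxy}-2-ethenyl-4-fluorobenzene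
Product: 6 3-[(3R)-3-(3-bromo-2-ethenyl-6-fluorophenoxy)-3-methylpent-4-en-1-yl]-2,2-dimethyloxirane (both oxirane epimers)
Conditions: mCPBA (1.05 equiv), CH2Cl2, −10 → 0 °C
Reagents that add atoms: meta-chloroperoxybenzoic acid (mCPBA), OOC(=O)c1cccc(Cl)c1
Why: Prilezhaev epoxidation is governed by alkene nucleophilicity, so the trisubstituted alkene reacts far faster than the monosubstituted vinyl group or the twisted doubly ortho-substituted styrene; the new oxirane centre forms unselectively but is erased in step 5.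

Step 4
Reactants: 6 3-[(3R)-3-(3-bromo-2-ethenyl-6-fluorophenoxy)-3-methylpent-4-en-1-yl]-2,2-dimethyloxirane
Product: 7 (6R)-6-(3-bromo-2-ethenyl-6-fluorophenoxy)-2,6-dimethyl-3-(phenylselanyl)oct-7-en-2-ol (both C3 epimers)
Conditions: (PhSe)2 (0.6 equiv), NaBH4 (1.3 equiv), EtOH, 0 °C → rt; then 6, 78 °C; aqueous work-up
Reagents that add atoms: diphenyl diselenide, c1ccc(cc1)[Se][Se]c1ccccc1
Why: SN2 ring opening of the trisubstituted epoxide by the soft selenolate occurs at the less hindered secondary carbon (first half of the Sharpless epoxide-to-allylic-alcohol transposition), giving the tertiary alcohol with selenium on the neighbouring carbon.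

Step 5
Reactants: 7 (6R)-6-(3-bromo-2-ethenyl-6-fluorophenoxy)-2,6-dimethyl-3-(phenylselanyl)oct-7-en-2-ol
Product: 9 (3E,6R)-6-(3-bromo-2-ethenyl-6-fluorophenoxy)-2,6-dimethylocta-3,7-dien-2-ol, via selenoxide 8 (not isolated)
Conditions: 30% aq. H2O2 (5 equiv), pyridine (2 equiv), THF, 0 °C → rt
Reagents that add atoms: none
Why: Oxidation to the selenoxide is followed by spontaneous syn-elimination (selenoxide elimination), which can only go away from the fully substituted carbinol carbon and so gives the E-configured tertiary allylic alcohol from both C3 epimers.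

Step 6
Reactants: 9 (3E,6R)-6-(3-bromo-2-ethenyl-6-fluorophenoxy)-2,6-dimethylocta-3,7-dien-2-ol
Product: 10 (3E)-5-[(2R)-5-bromo-8-fluoro-2-methyl-2H-chromen-2-yl]-2-methylpent-3-en-2-ol
Conditions: second-generation Grubbs catalyst RuCl2(=CHPh)(H2IMes)(PCy3) (5 mol%), CH2Cl2 (0.01 M), 40 °C
Reagents that add atoms: none
Why: Ring-closing olefin metathesis joins the two terminal alkenes into the six-membered pyran ring with loss of ethene, while the hindered internal E-alkene next to the quaternary carbinol does not compete and the quaternary stereocentre is untouched.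

Step 7
Reactants: 10 (3E)-5-[(2R)-5-bromo-8-fluoro-2-methyl-2H-chromen-2-yl]-2-methylpent-3-en-2-ol
Product: 13 (2R)-8-fluoro-2-[(2E)-4-hydroxy-4-methylpent-2-en-1-yl]-2-methyl-2H-chromene-5-carbaldehyde, via aryllithium lithium alkoxide 11 (not isolated), via lithium hemiaminal alkoxide 12 (not isolated)
Conditions: n-BuLi (2.2 equiv), THF, −78 °C; DMF (4 equiv), −78 → 0 °C; then H2O
Reagents that add atoms: N,N-dimethylformamide, CN(C)C=O
Why: After the first equivalent deprotonates the alcohol, bromine–lithium exchange is much faster at −78 °C than any deprotonation of the fluoroarene, and the aryllithium is formylated by DMF (Bouveault-type formylation).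

Step 8
Reactants: 13 (2R)-8-fluoro-2-[(2E)-4-hydroxy-4-methylpent-2-en-1-yl]-2-methyl-2H-chromene-5-carbaldehyde
Product: 14 (2R)-2-[(2E)-4-hydroxy-4-methylpent-2-en-1-yl]-2-methyl-8-(prop-2-en-1-yloxy)-2H-chromene-5-carbaldehyde
Conditions: allyl alcohol (4 equiv), NaH (2 equiv), DMF, 0 °C; then 13, 0 → 50 °C
Reagents that add atoms: allyl alcohol (prop-2-en-1-ol), C=CCO
Why: Nucleophilic aromatic substitution displaces the fluorine, now para to the formyl group, with the primary alkoxide through a Meisenheimer adduct, installing the C8 oxygen already protected as an allyl ether while excess allyl alcohol keeps the tertiary alcohol protonated.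

Step 9
Reactants: 15 1-(2,4-dihydroxyphenyl)ethan-1-one (2',4'-dihydroxyacetophenone)
Product: 16 1-[2,4-bis(prop-2-en-1-yloxy)phenyl]ethan-1-one
Conditions: allyl bromide (2.5 equiv), K2CO3 (3 equiv), DMF, 60 °C
Reagents that add atoms: allyl bromide, C=CCBr
Why: Williamson ether synthesis, in which warming in DMF is enough to alkylate the hydrogen-bonded ortho hydroxyl as well.

Step 10
Reactants: 14 (2R)-2-[(2E)-4-hydroxy-4-methylpent-2-en-1-yl]-2-methyl-8-(prop-2-en-1-yloxy)-2H-chromene-5-carbaldehyde; 16 1-[2,4-bis(prop-2-en-1-yloxy)phenyl]ethan-1-one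
Product: 18 (2E)-1-[2,4-bis(prop-2-en-1-yloxy)phenyl]-3-{(2R)-2-[(2E)-4-hydroxy-4-methylpent-2-en-1-yl]-2-methyl-8-(prop-2-en-1-yloxy)-2H-chromen-5-yl}prop-2-en-1-one, via aldol adduct 17 (not isolated)
Conditions: KOH (50% aq.), EtOH, rt, 24–48 h
Reagents that add atoms: none
Why: Claisen–Schmidt (crossed aldol) condensation, in which the non-enolisable aldehyde accepts the methyl ketone enolate and E1cB dehydration of the aldol gives the conjugated (E)-chalcone, forming the key C–C bond between the two fragments.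

Step 11
Reactants: 18 (2E)-1-[2,4-bis(prop-2-en-1-yloxy)phenyl]-3-{(2R)-2-[(2E)-4-hydroxy-4-methylpent-2-en-1-yl]-2-methyl-8-(prop-2-en-1-yloxy)-2H-chromen-5-yl}prop-2-en-1-one
Product: 19 1-[2,4-bis(prop-2-en-1-yloxy)phenyl]-3-{(2R)-2-[(2E)-4-hydroxy-4-methylpent-2-en-1-yl]-2-methyl-8-(prop-2-en-1-yloxy)-2H-chromen-5-yl}propan-1-one
Conditions: [(Ph3P)CuH]6 (5 mol%), PhMe2SiH (1.5 equiv), t-BuOH (1.5 equiv), toluene, rt
Reagents that add atoms: none
Why: Copper hydride conjugate reduction (Stryker-type 1,4-hydride addition) is specific for the electron-poor enone C=C, so the chromene alkene, the side-chain alkene and the three allyl ethers are left alone, and the copper enolate is protonated by t-BuOH.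

Step 12
Reactants: 19 1-[2,4-bis(prop-2-en-1-yloxy)phenyl]-3-{(2R)-2-[(2E)-4-hydroxy-4-methylpent-2-en-1-yl]-2-methyl-8-(prop-2-en-1-yloxy)-2H-chromen-5-yl}propan-1-one
Product: 20 1-(2,4-dihydroxyphenyl)-3-{(2R)-8-hydroxy-2-[(2E)-4-hydroxy-4-methylpent-2-en-1-yl]-2-methyl-2H-chromen-5-yl}propan-1-one (CNP0311864.1)
Conditions: Pd(PPh3)4 (10 mol%), morpholine (10 equiv), THF, rt, dark
Reagents that add atoms: none
Why: Tsuji–Trost-type deallylation, in which zerovalent palladium ionises the three allyl aryl ethers and morpholine traps the π-allyl units under neutral conditions at room temperature, sparing the acid-sensitive tertiary allylic alcohol, the ketone and the chromene.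

**Compound list**
1 | (R)-(−)-linalool, (3R)-3,7-dimethylocta-1,6-dien-3-ol | CC(C)=CCC[C@@](C)(O)C=C | starting material
2 | 6-bromo-2,3-difluorobenzaldehyde | O=Cc1c(F)c(F)ccc1Br | starting material
3 | potassium (3R)-3,7-dimethylocta-1,6-dien-3-olate | CC(C)=CCC[C@@](C)([O-])C=C.[K+] | intermediate
4 | 6-bromo-2-{[(3R)-3,7-dimethylocta-1,6-dien-3-yl]oxy}-3-fluorobenzaldehyde | CC(C)=CCC[C@@](C)(Oc1c(F)ccc(Br)c1C=O)C=C | intermediate
5 | 1-bromo-3-{[(3R)-3,7-dimethylocta-1,6-dien-3-yl]oxy}-2-ethenyl-4-fluorobenzene | CC(C)=CCC[C@@](C)(Oc1c(F)ccc(Br)c1C=C)C=C | intermediate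
6 | 3-[(3R)-3-(3-bromo-2-ethenyl-6-fluorophenoxy)-3-methylpent-4-en-1-yl]-2,2-dimethyloxirane (both oxirane epimers) | CC1(C)OC1CC[C@@](C)(Oc2c(F)ccc(Br)c2C=C)C=C | intermediate
7 | (6R)-6-(3-bromo-2-ethenyl-6-fluorophenoxy)-2,6-dimethyl-3-(phenylselanyl)oct-7-en-2-ol (both C3 epimers) | CC(C)(O)C([Se]c1ccccc1)CC[C@@](C)(Oc1c(F)ccc(Br)c1C=C)C=C | intermediate
8 | (6R)-3-(benzeneseleninyl)-6-(3-bromo-2-ethenyl-6-fluorophenoxy)-2,6-dimethyloct-7-en-2-ol (selenoxide) | CC(C)(O)C([Se](=O)c1ccccc1)CC[C@@](C)(Oc1c(F)ccc(Br)c1C=C)C=C | intermediate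
9 | (3E,6R)-6-(3-bromo-2-ethenyl-6-fluorophenoxy)-2,6-dimethylocta-3,7-dien-2-ol | CC(C)(O)/C=C/C[C@@](C)(Oc1c(F)ccc(Br)c1C=C)C=C | intermediate
10 | (3E)-5-[(2R)-5-bromo-8-fluoro-2-methyl-2H-chromen-2-yl]-2-methylpent-3-en-2-ol | CC(C)(O)/C=C/C[C@]1(C)C=Cc2c(Br)ccc(F)c2O1 | intermediate
11 | lithium (3E)-5-[(2R)-8-fluoro-5-lithio-2-methyl-2H-chromen-2-yl]-2-methylpent-3-en-2-olate | CC(C)(O[Li])/C=C/C[C@]1(C)C=Cc2c([Li])ccc(F)c2O1 | intermediate
12 | dilithium salt of (dimethylamino){(2R)-8-fluoro-2-[(2E)-4-hydroxy-4-methylpent-2-en-1-yl]-2-methyl-2H-chromen-5-yl}methanol (DMF adduct of 11) | CC(C)(O[Li])/C=C/C[C@]1(C)C=Cc2c(C(O[Li])N(C)C)ccc(F)c2O1 | intermediate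
13 | (2R)-8-fluoro-2-[(2E)-4-hydroxy-4-methylpent-2-en-1-yl]-2-methyl-2H-chromene-5-carbaldehyde | CC(C)(O)/C=C/C[C@]1(C)C=Cc2c(C=O)ccc(F)c2O1 | intermediate
14 | (2R)-2-[(2E)-4-hydroxy-4-methylpent-2-en-1-yl]-2-methyl-8-(prop-2-en-1-yloxy)-2H-chromene-5-carbaldehyde | CC(C)(O)/C=C/C[C@]1(C)C=Cc2c(C=O)ccc(OCC=C)c2O1 | intermediate
15 | 1-(2,4-dihydroxyphenyl)ethan-1-one | CC(=O)c1ccc(O)cc1O | starting material
16 | 1-[2,4-bis(prop-2-en-1-yloxy)phenyl]ethan-1-one | CC(=O)c1ccc(OCC=C)cc1OCC=C | intermediate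
17 | 1-[2,4-bis(prop-2-en-1-yloxy)phenyl]-3-hydroxy-3-{(2R)-2-[(2E)-4-hydroxy-4-methylpent-2-en-1-yl]-2-methyl-8-(prop-2-en-1-yloxy)-2H-chromen-5-yl}propan-1-one (both carbinol epimers) | CC(C)(O)/C=C/C[C@]1(C)C=Cc2c(C(O)CC(=O)c3ccc(OCC=C)cc3OCC=C)ccc(OCC=C)c2O1 | intermediate
18 | (2E)-1-[2,4-bis(prop-2-en-1-yloxy)phenyl]-3-{(2R)-2-[(2E)-4-hydroxy-4-methylpent-2-en-1-yl]-2-methyl-8-(prop-2-en-1-yloxy)-2H-chromen-5-yl}prop-2-en-1-one | CC(C)(O)/C=C/C[C@]1(C)C=Cc2c(/C=C/C(=O)c3ccc(OCC=C)cc3OCC=C)ccc(OCC=C)c2O1 | intermediate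
19 | 1-[2,4-bis(prop-2-en-1-yloxy)phenyl]-3-{(2R)-2-[(2E)-4-hydroxy-4-methylpent-2-en-1-yl]-2-methyl-8-(prop-2-en-1-yloxy)-2H-chromen-5-yl}propan-1-one | CC(C)(O)/C=C/C[C@]1(C)C=Cc2c(CCC(=O)c3ccc(OCC=C)cc3OCC=C)ccc(OCC=C)c2O1 | intermediate
20 | 1-(2,4-dihydroxyphenyl)-3-{(2R)-8-hydroxy-2-[(2E)-4-hydroxy-4-methylpent-2-en-1-yl]-2-methyl-2H-chromen-5-yl}propan-1-one | CC(C)(O)/C=C/C[C@]1(C)C=Cc2c(CCC(=O)c3ccc(O)cc3O)ccc(O)c2O1 | target

**Totals**
Total step count: 12.
Longest linear sequence: 11 steps (steps 1–8 and 10–12, from 1 and 2); step 9 is the one-step side branch.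
Handling note: from 10 onward the 2H-chromenes are kept below about 60 °C and away from UV light, because electrocyclic ring opening to the ortho-quinone methide is the only pathway that could scramble C2.

**Three steps most likely to fail, with fallbacks**

Step 1 (SNAr of a hindered tertiary alkoxide next to a formyl group). The alkoxide may add to or cleave the doubly ortho-halogenated formyl group instead of displacing fluoride. The fallback sets out from 2 and comes back at 4. Compound 2 is converted in one pot (NH2OH·HCl, HCO2Na, HCO2H, 100 °C) through 6-bromo-2,3-difluorobenzaldehyde oxime F1 into 6-bromo-2,3-difluorobenzonitrile F2, whose activating group cannot be attacked reversibly or lost. F2 is treated with 3 (THF, 0 °C → rt) to give 6-bromo-2-{[(3R)-3,7-dimethylocta-1,6-dien-3-yl]oxy}-3-fluorobenzonitrile F3. Reduction with i-Bu2AlH (toluene, −78 °C) gives, after mild hydrolysis of the aluminium imide, 1-(6-bromo-2-{[(3R)-3,7-dimethylocta-1,6-dien-3-yl]oxy}-3-fluorophenyl)methanimine F4, which is hydrolysed on wet silica/aq. citric acid to 4.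

Step 8 (alkoxide SNAr in the presence of a free aldehyde). Allyloxide may reduce or add to the aldehyde faster than it displaces the fluoride flanked by the ring oxygen. The fallback sets out from 13 and comes back at 14. KOSiMe3 (3 equiv, THF, rt → 50 °C) is used as an anhydrous hydroxide equivalent and first gives (2R)-2-[(2E)-4-hydroxy-4-methylpent-2-en-1-yl]-2-methyl-8-[(trimethylsilyl)oxy]-2H-chromene-5-carbaldehyde F5. F5 is desilylated in the flask by a second equivalent of silanolate and, after aq. NH4Cl, gives (2R)-8-hydroxy-2-[(2E)-4-hydroxy-4-methylpent-2-en-1-yl]-2-methyl-2H-chromene-5-carbaldehyde F6. Williamson O-allylation of F6 (allyl bromide, K2CO3, acetone, 50 °C) returns 14.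

Step 11 (1,4-reduction of one C=C among six). If over-reduction, allyl ether loss or poor conversion cannot be suppressed, the enone is avoided altogether; the fallback sets out from 14 (together with 16) and comes back at 19. NaBH4 (MeOH, 0 °C) reduces 14 to (3E)-5-[(2R)-5-(hydroxymethyl)-2-methyl-8-(prop-2-en-1-yloxy)-2H-chromen-2-yl]-2-methylpent-3-en-2-ol F7. MsCl/Et3N/LiCl (THF, 0 °C → rt) activates only the primary benzylic hydroxyl, through {(2R)-2-[(2E)-4-hydroxy-4-methylpent-2-en-1-yl]-2-methyl-8-(prop-2-en-1-yloxy)-2H-chromen-5-yl}methyl methanesulfonate F8, to give (3E)-5-[(2R)-5-(chloromethyl)-2-methyl-8-(prop-2-en-1-yloxy)-2H-chromen-2-yl]-2-methylpent-3-en-2-ol F9. Ketone 16 is converted with LiN(SiMe3)2 (THF, −78 °C, 2.5 equiv of enolate) into lithium 1-[2,4-bis(prop-2-en-1-yloxy)phenyl]ethen-1-olate F10, which is alkylated by F9 (cat. NaI, −78 °C → rt) to give 19 directly.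

**Further compounds**
F1 | step 1 | 6-bromo-2,3-difluorobenzaldehyde oxime | ON=Cc1c(F)c(F)ccc1Br
F2 | step 1 | 6-bromo-2,3-difluorobenzonitrile | N#Cc1c(F)c(F)ccc1Br
F3 | step 1 | 6-bromo-2-{[(3R)-3,7-dimethylocta-1,6-dien-3-yl]oxy}-3-fluorobenzonitrile | CC(C)=CCC[C@@](C)(Oc1c(F)ccc(Br)c1C#N)C=C
F4 | step 1 | 1-(6-bromo-2-{[(3R)-3,7-dimethylocta-1,6-dien-3-yl]oxy}-3-fluorophenyl)methanimine | CC(C)=CCC[C@@](C)(Oc1c(F)ccc(Br)c1C=N)C=C
F5 | step 8 | (2R)-2-[(2E)-4-hydroxy-4-methylpent-2-en-1-yl]-2-methyl-8-[(trimethylsilyl)oxy]-2H-chromene-5-carbaldehyde | CC(C)(O)/C=C/C[C@]1(C)C=Cc2c(C=O)ccc(O[Si](C)(C)C)c2O1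
F6 | step 8 | (2R)-8-hydroxy-2-[(2E)-4-hydroxy-4-methylpent-2-en-1-yl]-2-methyl-2H-chromene-5-carbaldehyde | CC(C)(O)/C=C/C[C@]1(C)C=Cc2c(C=O)ccc(O)c2O1
F7 | step 11 | (3E)-5-[(2R)-5-(hydroxymethyl)-2-methyl-8-(prop-2-en-1-yloxy)-2H-chromen-2-yl]-2-methylpent-3-en-2-ol | CC(C)(O)/C=C/C[C@]1(C)C=Cc2c(CO)ccc(OCC=C)c2O1
F8 | step 11 | {(2R)-2-[(2E)-4-hydroxy-4-methylpent-2-en-1-yl]-2-methyl-8-(prop-2-en-1-yloxy)-2H-chromen-5-yl}methyl methanesulfonate | CC(C)(O)/C=C/C[C@]1(C)C=Cc2c(COS(C)(=O)=O)ccc(OCC=C)c2O1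
F9 | step 11 | (3E)-5-[(2R)-5-(chloromethyl)-2-methyl-8-(prop-2-en-1-yloxy)-2H-chromen-2-yl]-2-methylpent-3-en-2-ol | CC(C)(O)/C=C/C[C@]1(C)C=Cc2c(CCl)ccc(OCC=C)c2O1
F10 | step 11 | lithium 1-[2,4-bis(prop-2-en-1-yloxy)phenyl]ethen-1-olate | C=C(O[Li])c1ccc(OCC=C)cc1OCC=C
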